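**Plan**

- Feature used: in each (3S,4E)-4-formyl-3-(2-oxoethyl)hex-4-enoyl arm, the aldehyde carbon of the 2-oxoethyl branch and the ethylidene CH (C5 of the hexenoyl chain) are 1,5-related. Joining them gives a 4-hydroxy-3-methylcyclopentane with CHO and CH2CO2R on the next two ring carbons: the same ring, substituent pattern and absolute sense at the side-chain-bearing CH as the core cyclopentane. The target is therefore three copies of one cyclopentane.
- Cuts (retro): the acetonide on the 1,3-diol; the two ring bonds just named (forward: one twofold alkoxy-radical β-scission opens both arm rings); the two ester C–O bonds (double Mitsunobu, inversion at the core carbinol C7); then CH2CO2H (ozonolysis, Wolff) and CH(CH2OH)2 (allylic oxidation, hydroboration) back to one isopropenyl group.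
- Forward: (R)-carvone → Favorskii ring contraction to the cyclopentane → common diol 10 → core diol 13 and arm acid 19 → diester 20 → four aldehydes and two ethylidenes unveiled → acetonide removed.
- Stereochemistry: only C5 of (R)-carvone is bought; it becomes the side-chain-bearing CH of all three rings. C9 and C8 are relayed from it in one equilibration of a γ-keto ester, C7 by reagent approach and, in the core, Mitsunobu inversion. The (E)-alkenes come from thermodynamic E1cB.

Key step: step 18

Locants: in every cyclopentane, C5 = ring CH bearing the side chain derived from the isopropenyl group, C6 = ring CH2, C7 = carbinol (or carbonyl) carbon, C8 = CH–CH3, C9 = ring CH bearing C1 (CO2Me, CH2O or CHO). Primed locants refer to the two arm rings.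

Assumption: in ester 6 the CO2Me group is taken as cis to the isopropenyl group and trans to the methyl group, and methyl and acetal oxygen as cis. C7–C9 are erased and reset in steps 5–7, so the route depends only on C5 and on the ring-contracted constitution.

**Route**

Step 1
Reactants: 1 (R)-(−)-carvone
Product: 2 (1R,4R,6R)-1-methyl-4-(prop-1-en-2-yl)-7-oxabicyclo[4.1.0]heptan-2-one
Conditions: 35% H2O2, aq. NaOH, MeOH, 0 °C
Reagents that add atoms: hydrogen peroxide, OO
Why: Weitz–Scheffer nucleophilic epoxidation of the enone: hydroperoxide should add to C3 anti to the C5 isopropenyl group, so that the epoxide is trans to it.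

Step 2
Reactants: 2 carvone epoxide
Product: 3 (2S,3R,5R)-2-chloro-3-hydroxy-2-methyl-5-(prop-1-en-2-yl)cyclohexan-1-one
Conditions: LiCl, CF3CO2H, THF, rt
Reagents that add atoms: lithium chloride, [Li+].[Cl-]
Why: Acid-promoted SN2 opening of the α,β-epoxy ketone by chloride at the carbonyl-activated α-carbon should give, with inversion, the α-chloro-β-hydroxy ketone needed for ring contraction.

Step 3
Reactants: 3 chlorohydrin
Product: 4 (2S,3R,5R)-2-chloro-2-methyl-3-(oxan-2-yloxy)-5-(prop-1-en-2-yl)cyclohexan-1-one (both acetal epimers)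
Conditions: 3,4-dihydro-2H-pyran, PPTS (cat.), CH2Cl2, rt
Reagents that add atoms: 3,4-dihydro-2H-pyran, C1=COCCC1
Why: Acid-catalysed acetalisation masks the hydroxyl, which would otherwise re-close the epoxide under the basic conditions of the next step.

Step 4
Reactants: 4 chloro ketone THP ether
Product: 6 methyl (1R,2S,3R,5R)-2-methyl-3-(oxan-2-yloxy)-5-(prop-1-en-2-yl)cyclopentane-1-carboxylate, via cyclopropanone 5 (not isolated)
Conditions: NaOMe, MeOH, 0 °C → rt
Reagents that add atoms: sodium methoxide, C[O-].[Na+]
Why: Favorskii rearrangement: the C6 enolate displaces chloride to give cyclopropanone 5, which methoxide opens toward the methyl-bearing carbon (carbanion stabilised by the β-acetal oxygen), so that the six-membered ring contracts to the cyclopentane ester with C5 untouched.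

Step 5
Reactants: 6 cyclopentane ester THP ether
Product: 7 methyl (1R,2S,5R)-2-methyl-3-oxo-5-(prop-1-en-2-yl)cyclopentane-1-carboxylate
Conditions: Jones reagent (CrO3, H2SO4, H2O), acetone, 0 °C
Reagents that add atoms: none
Why: Jones oxidation in aqueous acid hydrolyses the acetal and oxidises the liberated secondary alcohol to the ketone, which makes C8 (α to the ketone) epimerisable beside C9 (α to the ester).

Step 6
Reactants: 7 keto ester
Product: 8 methyl (1S,2R,5R)-2-methyl-3-oxo-5-(prop-1-en-2-yl)cyclopentane-1-carboxylate (all-trans)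
Conditions: NaOMe (cat.), MeOH, rt
Reagents that add atoms: none
Why: Base-mediated equilibration of the γ-keto ester through the ketone and ester enolates should relay the fixed C5 centre to C9 and then to C8, the all-trans isomer being the only one without a cis-vicinal pair.

Step 7
Reactants: 8 all-trans keto ester
Product: 10 (1S,2R,3S,4R)-3-(hydroxymethyl)-2-methyl-4-(prop-1-en-2-yl)cyclopentan-1-ol, via hydroxy ester 9 (not isolated)
Conditions: L-Selectride, THF, −78 °C; then LiAlH4, −78 → 0 °C; Rochelle salt work-up
Reagents that add atoms: none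
Why: The bulky trialkylborohydride should attack the ketone from the face opposite to the adjacent C8 methyl and the C5 side chain (the mode known for 2,3-trans-disubstituted cyclopentanones), setting C7 with OH cis to methyl and trans to C9, after which LiAlH4 reduces the ester.

Step 8
Reactants: 10 common diol
Product: 11 (1S,2R,3S,4R)-3-(hydroxymethyl)-4-(3-hydroxyprop-1-en-2-yl)-2-methylcyclopentan-1-ol
Conditions: SeO2 (cat.), t-BuOOH, CH2Cl2, rt
Reagents that add atoms: selenium dioxide, O=[Se]=O (delivers the oxygen; re-oxidised by tert-butyl hydroperoxide, CC(C)(C)OO)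
Why: Selenium dioxide allylic oxidation (ene reaction, then [2,3]-sigmatropic shift) of the 1,1-disubstituted alkene should hydroxylate the methyl group and return the double bond to its place.

Step 9
Reactants: 11 allylic triol
Product: 12 2-[(1R,2S,3R,4S)-4-hydroxy-2-(hydroxymethyl)-3-methylcyclopentyl]propane-1,3-diol
Conditions: BH3·THF (excess), THF, 0 °C → rt; then NaOH, H2O2
Reagents that add atoms: hydrogen peroxide, OO
Why: Anti-Markovnikov hydroboration–oxidation of the 1,1-disubstituted alkene gives the second CH2OH; the carbon so formed bears two identical arms, so no stereocentre arises.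

Step 10
Reactants: 12 tetraol
Product: 13 (1S,2R,3S,4R)-4-(2,2-dimethyl-1,3-dioxan-5-yl)-3-(hydroxymethyl)-2-methylcyclopentan-1-ol
Conditions: Me2C(OMe)2, PPTS (cat.), acetone, rt
Reagents that add atoms: 2,2-dimethoxypropane, COC(C)(C)OC
Why: Thermodynamic acetalisation selects the 1,3-diol (six-membered 1,3-dioxane) over any pairing with the other two hydroxyls (seven- or eight-membered rings), which leaves exactly the two hydroxyls to be acylated.

Step 11
Reactants: 10 common diol
Product: 14 bis(tert-butyldimethylsilyl) ether of 10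
Conditions: TBSOTf, 2,6-lutidine, CH2Cl2, 0 °C
Reagents that add atoms: tert-butyldimethylsilyl trifluoromethanesulfonate, CC(C)(C)[Si](C)(C)OS(=O)(=O)C(F)(F)F
Why: Silylation of both hydroxyls with the reactive silyl triflate protects them through enolate, diazo and coupling chemistry.

Step 12
Reactants: 14 bis-silyl ether
Product: 15 1-[(1R,2R,3R,4S)-4-(tert-butyldimethylsilyloxy)-2-(tert-butyldimethylsilyloxymethyl)-3-methylcyclopentyl]ethan-1-one
Conditions: O3, CH2Cl2, −78 °C; then Me2S
Reagents that add atoms: ozone, [O-][O+]=O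
Why: Ozonolysis of the only alkene gives the methyl ketone; C5 becomes α to a carbonyl but already holds the thermodynamically preferred trans relation to C9, so it should not drift.

Step 13
Reactants: 15 methyl ketone
Product: 17 2-diazo-1-[(1R,2R,3R,4S)-4-(tert-butyldimethylsilyloxy)-2-(tert-butyldimethylsilyloxymethyl)-3-methylcyclopentyl]ethan-1-one, via trifluoroacetyl ketone 16 (not isolated)
Conditions: LiHMDS, THF, −78 °C; CF3CO2CH2CF3; then MsN3, Et3N, H2O, MeCN, rt
Reagents that add atoms: methanesulfonyl azide, CS(=O)(=O)N=[N+]=[N-]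
Why: Detrifluoroacetylative Regitz diazo transfer: kinetic deprotonation at the methyl group, trifluoroacetylation to 16 and transfer of N2 from the sulfonyl azide with loss of the trifluoroacetyl group give the terminal α-diazo ketone without touching C5–H.

Step 14
Reactants: 17 diazo ketone
Product: 19 2-[(1S,2S,3R,4S)-4-(tert-butyldimethylsilyloxy)-2-(tert-butyldimethylsilyloxymethyl)-3-methylcyclopentyl]acetic acid, via ketene 18 (not isolated)
Conditions: PhCO2Ag (cat.), Et3N, THF/H2O, rt, dark
Reagents that add atoms: water, O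
Why: Silver-catalysed Wolff rearrangement (the second half of an Arndt–Eistert homologation): C5 migrates with retention to give ketene 18, which water traps as the acetic acid side chain.

Step 15
Reactants: 13 core diol; 19 arm acid (excess, at least two equivalents)
Product: 20 core diester carrying the acetonide and four silyl ethers (core ring 1S,2R,3R,5R; C7 inverted)
Conditions: PPh3, DIAD, toluene/THF, 0 °C → rt
Reagents that add atoms: none
Why: Mitsunobu esterification: the primary hydroxyl is displaced at CH2 and the secondary C7 hydroxyl with inversion (SN2 on the alkoxyphosphonium from the face bearing only H at C8), so both ester bonds form in one operation and C7 ends trans to the methyl group as in the target.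

Step 16
Reactants: 20 tetrasilylated diester
Product: 21 diester tetraol (each arm: free C1′H2OH and C7′–OH; acetonide kept)
Conditions: HF·pyridine, pyridine, THF, 0 °C → rt
Reagents that add atoms: none
Why: Fluoride-mediated cleavage of the four silyl ethers under buffered, non-basic conditions keeps the acetonide and avoids alkoxide attack of the freed arm hydroxyls on the linking esters.

Step 17
Reactants: 21 diester tetraol
Product: 22 bis(hydroxy aldehyde) diester (each arm: C1′HO and free C7′–OH)
Conditions: TEMPO (cat.), PhI(OAc)2, CH2Cl2, rt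
Reagents that add atoms: none
Why: Oxoammonium (TEMPO) oxidation with PhI(OAc)2 is selective for primary over secondary alcohols, so each arm gains its C1′ aldehyde while the C7′ carbinol, trans to it and therefore unable to form a lactol, stays free.

Step 18
Reactants: 22 bis(hydroxy aldehyde) diester
Product: 24 acetonide of the target (four aldehydes, two (E)-ethylidenes), via bis(iodo aldehyde) 23 (not isolated)
Conditions: PhI(OAc)2, I2, CH2Cl2, hν (visible), rt; then Et3N, 0 °C → rt
Reagents that add atoms: none
Why: Each arm cyclopentanol is converted by PhI(OAc)2/I2 into its hypoiodite, whose O–I bond is homolysed by light; the cyclopentyloxy radical undergoes β-scission of the strained ring at the more substituted C7′–C8′ bond, so that C7′ becomes the aldehyde of the 2-oxoethyl branch and the secondary C8′ radical is trapped by iodine. The β-iodo aldehyde 23 then loses HI by E1cB on addition of Et3N, the acidic C9′–H being α to the formyl group, which places the double bond only between C8′ and C9′ and should give the thermodynamically preferred (E)-2-ethylidene aldehyde. The closest known reaction type is the hypoiodite (alkoxy-radical) β-fragmentation of secondary cycloalkanols to ω-iodo aldehydes followed by dehydroiodination; no ring is closed, two rings are opened. No new stereocentre is formed: C8′ and C9′ become sp2 and C5′, the only centre kept in each arm, is not touched. The step needs β-scission to outrun 1,5-hydrogen transfer and to choose C7′–C8′ over C7′–C6′; ring strain and the secondary versus primary radical secure the regiochemistry, and the trans disposition of the C7′ oxygen and the C9′ formyl group, fixed in step 7, keeps the weak aldehydic C–H out of reach. The core hydroxyls are masked as the acetonide, so only the two arm carbinols form hypoiodites.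

Step 19
Reactants: 24 acetonide of the target
Product: 25 target, [(1S,2R,3R,5R)-5-(1,3-dihydroxypropan-2-yl)-2-methyl-3-{[(3S,4E)-4-formyl-3-(2-oxoethyl)hex-4-enoyl]oxy}cyclopentyl]methyl (3S,4E)-4-formyl-3-(2-oxoethyl)hex-4-enoate
Conditions: AcOH/H2O (4:1), rt
Reagents that add atoms: none
Why: Mild aqueous acid hydrolysis of the 1,3-dioxane ketal, which is more labile than the esters and leaves the aldehydes as such after work-up, releases the 1,3-diol.

**Compound list**

1 | (R)-(−)-carvone | CC1=CC[C@H](CC1=O)C(C)=C | starting material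
2 | (1R,4R,6R)-1-methyl-4-(prop-1-en-2-yl)-7-oxabicyclo[4.1.0]heptan-2-one | CC(=C)[C@H]1CC(=O)[C@]2(C)O[C@@H]2C1 | intermediate
3 | (2S,3R,5R)-2-chloro-3-hydroxy-2-methyl-5-(prop-1-en-2-yl)cyclohexan-1-one | CC(=C)[C@H]1CC(=O)[C@@](C)(Cl)[C@H](O)C1 | intermediate
4 | (2S,3R,5R)-2-chloro-2-methyl-3-(oxan-2-yloxy)-5-(prop-1-en-2-yl)cyclohexan-1-one | CC(=C)[C@H]1CC(=O)[C@@](C)(Cl)[C@H](OC2CCCCO2)C1 | intermediate
5 | 1-methyl-2-(oxan-2-yloxy)-4-(prop-1-en-2-yl)bicyclo[3.1.0]hexan-6-one (Favorskii cyclopropanone) | O=C1[C@@]2(C)[C@H](OC3CCCCO3)C[C@H]([C@@H]12)C(C)=C | intermediate (not isolated)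
6 | methyl (1R,2S,3R,5R)-2-methyl-3-(oxan-2-yloxy)-5-(prop-1-en-2-yl)cyclopentane-1-carboxylate | COC(=O)[C@H]1[C@H](C)[C@H](OC2CCCCO2)C[C@H]1C(C)=C | intermediate
7 | methyl (1R,2S,5R)-2-methyl-3-oxo-5-(prop-1-en-2-yl)cyclopentane-1-carboxylate | COC(=O)[C@H]1[C@H](C)C(=O)C[C@H]1C(C)=C | intermediate
8 | methyl (1S,2R,5R)-2-methyl-3-oxo-5-(prop-1-en-2-yl)cyclopentane-1-carboxylate | COC(=O)[C@@H]1[C@@H](C)C(=O)C[C@H]1C(C)=C | intermediate
9 | methyl (1S,2R,3S,5R)-3-hydroxy-2-methyl-5-(prop-1-en-2-yl)cyclopentane-1-carboxylate | COC(=O)[C@@H]1[C@@H](C)[C@@H](O)C[C@H]1C(C)=C | intermediate (not isolated)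
10 | (1S,2R,3S,4R)-3-(hydroxymethyl)-2-methyl-4-(prop-1-en-2-yl)cyclopentan-1-ol | OC[C@@H]1[C@@H](C)[C@@H](O)C[C@H]1C(C)=C | intermediate
11 | (1S,2R,3S,4R)-3-(hydroxymethyl)-4-(3-hydroxyprop-1-en-2-yl)-2-methylcyclopentan-1-ol | OC[C@@H]1[C@@H](C)[C@@H](O)C[C@H]1C(=C)CO | intermediate
12 | 2-[(1R,2S,3R,4S)-4-hydroxy-2-(hydroxymethyl)-3-methylcyclopentyl]propane-1,3-diol | OC[C@@H]1[C@@H](C)[C@@H](O)C[C@H]1C(CO)CO | intermediate
13 | (1S,2R,3S,4R)-4-(2,2-dimethyl-1,3-dioxan-5-yl)-3-(hydroxymethyl)-2-methylcyclopentan-1-ol | OC[C@@H]1[C@@H](C)[C@@H](O)C[C@H]1C2COC(C)(C)OC2 | intermediate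
14 | bis(tert-butyldimethylsilyl) ether of 10 | CC(C)(C)[Si](C)(C)OC[C@@H]1[C@@H](C)[C@@H](O[Si](C)(C)C(C)(C)C)C[C@H]1C(C)=C | intermediate
15 | 1-[(1R,2R,3R,4S)-4-(tert-butyldimethylsilyloxy)-2-(tert-butyldimethylsilyloxymethyl)-3-methylcyclopentyl]ethan-1-one | CC(C)(C)[Si](C)(C)OC[C@@H]1[C@@H](C)[C@@H](O[Si](C)(C)C(C)(C)C)C[C@H]1C(C)=O | intermediate
16 | 4,4,4-trifluoro-1-[the cyclopentyl group of 15]butane-1,3-dione | CC(C)(C)[Si](C)(C)OC[C@@H]1[C@@H](C)[C@@H](O[Si](C)(C)C(C)(C)C)C[C@H]1C(=O)CC(=O)C(F)(F)F | intermediate (not isolated)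
17 | 2-diazo-1-[the cyclopentyl group of 15]ethan-1-one | CC(C)(C)[Si](C)(C)OC[C@@H]1[C@@H](C)[C@@H](O[Si](C)(C)C(C)(C)C)C[C@H]1C(=O)C=[N+]=[N-] | intermediate
18 | 2-[the cyclopentyl group of 15]ethen-1-one (ketene) | CC(C)(C)[Si](C)(C)OC[C@@H]1[C@@H](C)[C@@H](O[Si](C)(C)C(C)(C)C)C[C@H]1C=C=O | intermediate (not isolated)
19 | 2-[(1S,2S,3R,4S)-4-(tert-butyldimethylsilyloxy)-2-(tert-butyldimethylsilyloxymethyl)-3-methylcyclopentyl]acetic acid | CC(C)(C)[Si](C)(C)OC[C@@H]1[C@@H](C)[C@@H](O[Si](C)(C)C(C)(C)C)C[C@H]1CC(=O)O | intermediate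
20 | diester of the C7-inverted core diol (ring 1S,2R,3R,5R, acetonide kept) carrying the acyl group of 19 on both oxygens | CC(C)(C)[Si](C)(C)OC[C@@H]1[C@@H](C)[C@@H](O[Si](C)(C)C(C)(C)C)C[C@H]1CC(=O)OC[C@@H]2[C@@H](C)[C@H](OC(=O)C[C@@H]3C[C@H](O[Si](C)(C)C(C)(C)C)[C@H](C)[C@H]3CO[Si](C)(C)C(C)(C)C)C[C@H]2C4COC(C)(C)OC4 | intermediate
21 | diester tetraol (20 without the four silyl groups) | OC[C@@H]1[C@@H](C)[C@@H](O)C[C@H]1CC(=O)OC[C@@H]2[C@@H](C)[C@H](OC(=O)C[C@@H]3C[C@H](O)[C@H](C)[C@H]3CO)C[C@H]2C4COC(C)(C)OC4 | intermediate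
22 | bis(hydroxy aldehyde) diester (each arm 2-formyl-4-hydroxy-3-methylcyclopentylacetyl) | O=C[C@@H]1[C@@H](C)[C@@H](O)C[C@H]1CC(=O)OC[C@@H]2[C@@H](C)[C@H](OC(=O)C[C@@H]3C[C@H](O)[C@H](C)[C@H]3C=O)C[C@H]2C4COC(C)(C)OC4 | intermediate
23 | bis(β-iodo aldehyde) diester (each arm 4-formyl-5-iodo-3-(2-oxoethyl)hexanoyl, iodide epimers) | O=C[C@H](C(C)I)[C@@H](CC=O)CC(=O)OC[C@@H]1[C@@H](C)[C@H](OC(=O)C[C@H](CC=O)[C@H](C=O)C(C)I)C[C@H]1C2COC(C)(C)OC2 | intermediate (not isolated)
24 | acetonide of the target | C/C=C(/C=O)[C@@H](CC=O)CC(=O)OC[C@@H]1[C@@H](C)[C@H](OC(=O)C[C@H](CC=O)/C(C=O)=C\C)C[C@H]1C2COC(C)(C)OC2 | intermediate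
25 | [(1S,2R,3R,5R)-5-(1,3-dihydroxypropan-2-yl)-2-methyl-3-{[(3S,4E)-4-formyl-3-(2-oxoethyl)hex-4-enoyl]oxy}cyclopentyl]methyl (3S,4E)-4-formyl-3-(2-oxoethyl)hex-4-enoate | C/C=C(/C=O)[C@@H](CC=O)CC(=O)OC[C@@H]1[C@@H](C)[C@H](OC(=O)C[C@H](CC=O)/C(C=O)=C\C)C[C@H]1C(CO)CO | target

**Count and risks**

Total steps: 19. Longest linear sequence: 16 (steps 1–7, 11–14, 15–19); the core branch (steps 8–10) joins at step 15.

Steps most likely to fail:

1. Step 18. The twofold radical ring opening may be eroded by hydrogen transfer to the alkoxy radical, by incomplete conversion of the second arm, or by degradation of the aldehydes under iodine and light. Fallback: setting out from 21, all four hydroxyls are oxidised with Dess–Martin periodinane to the bis(keto aldehyde) F1. Norrish type I photolysis (about 300 nm, benzene) should then cleave each cyclopentanone at the more substituted C7′–C8′ bond, and the acyl radical takes the hydrogen from C9′ (the cyclopentanone to 4-alkenal photoreaction), giving the C7′ aldehyde and the C8′=C9′ alkene directly. A catalytic amount of iodine equilibrates the enals to (E), and the route is rejoined at 24.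

2. Step 15. Displacement at the hindered secondary C7 carbinol by a weakly acidic, valuable acid may be slow, may proceed partly with retention through an acyloxyphosphonium pathway, or may give way to elimination. Fallback: setting out from 13, a Mitsunobu reaction with the more acidic 4-nitrobenzoic acid gives the C7-inverted bis(4-nitrobenzoate) F2. Methanolysis (K2CO3, MeOH) gives the C7-epimeric diol F3, which is acylated twice with 19 under Yamaguchi conditions, with retention, to return to 20.

3. Step 8. The ene step may take the ring methine hydrogen at C5 instead of a methyl hydrogen (loss of the only bought stereocentre as a tertiary alcohol), and the product may be over-oxidised to the enal. Fallback: setting out from 10, epoxidation of the isopropenyl group (mCPBA, NaHCO3) gives the epoxide F4 (epimers at the new quaternary carbon). Isomerisation with a bulky amide base (diethylaluminium 2,2,6,6-tetramethylpiperidide, excess), which removes a proton from the unhindered methyl group, opens it to the allylic alcohol and returns to 11.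

Further compounds
F1 | step 18 | bis(keto aldehyde) diester (each arm 2-formyl-3-methyl-4-oxocyclopentylacetyl, acetonide kept) | O=C[C@@H]1[C@@H](C)C(=O)C[C@H]1CC(=O)OC[C@@H]2[C@@H](C)[C@H](OC(=O)C[C@@H]3CC(=O)[C@H](C)[C@H]3C=O)C[C@H]2C4COC(C)(C)OC4
F2 | step 15 | bis(4-nitrobenzoate) of the C7-inverted core diol | O=C(OC[C@@H]1[C@@H](C)[C@H](OC(=O)c2ccc(cc2)[N+](=O)[O-])C[C@H]1C3COC(C)(C)OC3)c4ccc(cc4)[N+](=O)[O-]
F3 | step 15 | (1R,2R,3S,4R)-4-(2,2-dimethyl-1,3-dioxan-5-yl)-3-(hydroxymethyl)-2-methylcyclopentan-1-ol | OC[C@@H]1[C@@H](C)[C@H](O)C[C@H]1C2COC(C)(C)OC2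
F4 | step 8 | (1S,2R,3R,4R)-3-(hydroxymethyl)-2-methyl-4-(2-methyloxiran-2-yl)cyclopentan-1-ol | OC[C@@H]1[C@@H](C)[C@@H](O)C[C@H]1C2(C)CO2
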